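**Retrosynthetic overview**
- Ring A (C4a, C5, C6, C7, C8, C8a; isochromanone numbering) has oxygen on C6 and C8, the C1 carboxyl carbon on C8a, a methyl on C5 and the C4–C3–C9 arm on C4a. This is the pattern left by a C-methylated poly-β-carbonyl chain that has folded and aromatised, and the route copies that event.
- Endgame cuts: the lactol ring is opened at O2–C3 to a C3 ketone and a C1 acid. The O–C9 bond is cut to a primary alcohol and benzyl-protected 2,4-dihydroxy-3,5,6-trimethylbenzoic acid (ring B), made from the commercial 3,6-dimethyl ester by one extra C-methylation at its C5.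
- Core cut: C4a–C8a of ring A, leading back to an open 2,4-diketo-dioxinone that keeps C3 as a silyl ether.
- Chain cuts: C4a–C5 (keto-dioxinone dianion plus Weinreb amide), C6–C7 (dioxinone dienolate plus propionyl chloride), C3–C4 (oxazolidinone syn-aldol, which fixes C4).
- Ring order: ring B is bought, ring A is made in step 6, and the lactol ring closes by itself in the last step.

Key step: step 6

Numbering: the atom numbers of the target (C1, O2, C3, C4, C4a, C5–C8, C8a, C9 = the CH2O carbon) are used for the corresponding atoms of all intermediates.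

Assumption: the C3 hemiketal centre equilibrates through ring–chain tautomerism, so the (3R) configuration drawn (OH anti to the C4 methyl) is taken to be the thermodynamically preferred one. Only C4 therefore has to be set by reagent control.

**Step 1**
Reactants: 1 (R)-4-benzyl-3-propionyloxazolidin-2-one; 2 2-[(4-methoxybenzyl)oxy]acetaldehyde
Product: 4 (R)-4-benzyl-3-[(2R,3R)-3-hydroxy-4-(4-methoxybenzyloxy)-2-methylbutanoyl]oxazolidin-2-one, via (Z)-dibutylboron enolate 3 (not isolated)
Conditions: Bu2BOTf, Et3N, CH2Cl2, 0 °C; 2, −78 → 0 °C; H2O2, MeOH, pH 7 buffer, 0 °C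
Reagents that add atoms: none
Why: Evans boron syn-aldol reaction, in which the (Z)-enolate 3 reacts through a closed Zimmerman–Traxler chair whose exposed face is dictated by the benzyl group of the (R)-auxiliary, so that C4 (2R in 4, the centre that survives to the target) and the temporary C3 carbinol (3R) are set together.

**Step 2**
Reactants: 4 aldol imide
Product: 5 (2R,3R)-3-hydroxy-N-methoxy-4-(4-methoxybenzyloxy)-N,2-dimethylbutanamide
Conditions: MeONHMe·HCl, AlMe3, THF, −10 °C → rt
Reagents that add atoms: N,O-dimethylhydroxylamine hydrochloride, CNOC.Cl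
Why: Weinreb transamidation with the aluminium amide, which the free C3 alkoxide guides to the exocyclic imide carbonyl; it is therefore run before silylation, since silylated aldol imides tend to suffer opening of the oxazolidinone ring, and it does not enolise C4.

**Step 3**
Reactants: 5 hydroxy Weinreb amide
Product: 6 (2R,3R)-3-(tert-butyldimethylsilyloxy)-N-methoxy-4-(4-methoxybenzyloxy)-N,2-dimethylbutanamide
Conditions: TBSOTf, 2,6-lutidine, CH2Cl2, 0 °C
Reagents that add atoms: tert-butyldimethylsilyl triflate, CC(C)(C)[Si](C)(C)OS(=O)(=O)C(F)(F)F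
Why: Silylation of a secondary alcohol with a silyl triflate and a hindered base, which blocks retro-aldol cleavage and holds C3 at the alcohol level so that C4 later has only one carbonyl neighbour.

**Step 4**
Reactants: 7 2,2,6-trimethyl-4H-1,3-dioxin-4-one; 8 propionyl chloride
Product: 10 2,2-dimethyl-6-(2-oxobutyl)-4H-1,3-dioxin-4-one, via lithium dienolate 9 (not isolated)
Conditions: LiN(SiMe3)2, THF, −78 °C; 8 (0.5 equiv), −78 → −20 °C
Reagents that add atoms: none
Why: Vinylogous Claisen-type C-acylation, in which the dienolate 9 attacks the acid chloride through its γ-carbon (future C7) to form the C6–C7 bond, the excess dienolate serving to take up the more acidic proton of the product.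

**Step 5**
Reactants: 10 keto-dioxinone; 6 silylated Weinreb amide
Product: 13 6-[(5R,6R)-6-(tert-butyldimethylsilyloxy)-7-(4-methoxybenzyloxy)-3,5-dimethyl-2,4-dioxoheptyl]-2,2-dimethyl-4H-1,3-dioxin-4-one (epimers at the carbon between the ketones plus enol forms), via dilithio dianion 11 (not isolated), via tetrahedral adduct 12 (not isolated)
Conditions: LiN(iPr)2 (2.1 equiv per 10), THF, −78 → −40 °C; 6 (0.5 equiv), −40 °C; AcOH, −78 °C
Reagents that add atoms: none
Why: Acylation of a β-dicarbonyl dianion by a Weinreb amide, in which the carbanion formed last (future C5) is the more reactive site and makes the C4a–C5 bond, while the chelated adduct 12 persists until the cold acidic quench, so that neither a second addition nor base contact of the C4–H next to the new ketone can occur.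

**Step 6**
Reactants: 13 diketo-dioxinone
Product: 15 5-[(2S,3R)-3-(tert-butyldimethylsilyloxy)-4-(4-methoxybenzyloxy)butan-2-yl]-7-hydroxy-2,2,6-trimethyl-4H-1,3-benzodioxin-4-one, via cyclic aldol 14 (not isolated)
Conditions: Et3N, 4 Å molecular sieves, CH2Cl2, rt
Reagents that add atoms: none
Why: Et3N reversibly removes a C7 proton (flanked by the dioxinone and the C6 ketone), the extended enolate adds through the dioxinone α-carbon (future C8a) to the C4a ketone to give the tertiary aldol 14, and E1cB loss of water across C4a–C5 followed by enolisation of the C6 carbonyl delivers the arene. The closest known reaction type is the base-mediated aldol aromatisation of 2,4-diketo-dioxinones to acetonide-masked resorcylates, a laboratory version of polyketide folding. Ring A closes in a 6-(enolexo)-exo-trig mode, because the reacting enolate bond C1=C8a lies outside the new six-membered ring and the C4a=O bond is exocyclic to it, a closure that the Baldwin enolate rules allow. No lasting stereocentre is made, since C4a and C5 of 14 become sp2 and the epimers of 13 therefore converge, while C4 and C3 are only carried through. The step needs C-cyclisation to outrun O-cyclisation to a pyranone, enolisation at C4 and β-elimination of the silyloxy group: the C5 methyl destabilises the planar enol of the C4a/C6 diketone by allylic strain and so leaves C4a a true ketone, the amine is too weak to remove the C4–H, which has a single carbonyl neighbour because C3 is a silyl ether, and room temperature avoids thermal loss of acetone to the acylketene. The product also has all its oxygens differentiated, with only the C6 hydroxyl free and C8–O and C1 tied in the acetonide.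

**Step 7**
Reactants: 15 phenol
Product: 16 5-[(2S,3R)-3-(tert-butyldimethylsilyloxy)-4-(4-methoxybenzyloxy)butan-2-yl]-7-methoxy-2,2,6-trimethyl-4H-1,3-benzodioxin-4-one
Conditions: MeI, K2CO3, acetone, rt
Reagents that add atoms: iodomethane, CI
Why: Williamson O-methylation, unambiguous because the C6 hydroxyl is the only acidic OH in 15 and the benzodioxinone tolerates carbonate in acetone.

**Step 8**
Reactants: 16 benzodioxinone
Product: 18 benzyl 6-(benzyloxy)-2-[(2S,3R)-3-(tert-butyldimethylsilyloxy)-4-(4-methoxybenzyloxy)butan-2-yl]-4-methoxy-3-methylbenzoate, via sodium phenoxide 17 (not isolated)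
Conditions: BnOH, NaH, THF, 0 → 40 °C; then BnBr, Bu4NI (cat.), DMF, rt
Reagents that add atoms: benzyl alcohol, OCc1ccccc1; benzyl bromide, BrCc1ccccc1
Why: Acyl substitution at the activated benzodioxinone carbonyl by benzyl alkoxide releases acetone and the C8 phenoxide 17, which is capped in the same flask by Williamson benzylation so that no free phenol meets DDQ, the Mitsunobu reagents or the periodinane later on.

**Step 9**
Reactants: 18 PMB ether
Product: 19 benzyl 6-(benzyloxy)-2-[(2S,3R)-3-(tert-butyldimethylsilyloxy)-4-hydroxybutan-2-yl]-4-methoxy-3-methylbenzoate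
Conditions: DDQ, CH2Cl2–pH 7 buffer, 0 °C
Reagents that add atoms: none
Why: Oxidative cleavage of a 4-methoxybenzyl ether by DDQ, which abstracts hydride from the most electron-rich benzylic CH2 and leaves plain benzyl groups, the silyl ether and the ester-deactivated ring A untouched at low temperature.

**Step 10**
Reactants: 20 methyl 2,4-dihydroxy-3,6-dimethylbenzoate
Product: 21 methyl 5-formyl-2,4-dihydroxy-3,6-dimethylbenzoate
Conditions: Cl2CHOMe, TiCl4, CH2Cl2, −10 °C → rt; ice–water
Reagents that add atoms: dichloromethyl methyl ether, COC(Cl)Cl; water, O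
Why: Rieche formylation of an activated resorcinol ring, regiochemically unambiguous because C5 of ring B (ortho to one hydroxyl, para to the other) is the only free ring position.

**Step 11**
Reactants: 21 aldehyde
Product: 22 methyl 2,4-dihydroxy-3,5,6-trimethylbenzoate
Conditions: Et3SiH, CF3CO2H, CH2Cl2, 0 °C → rt
Reagents that add atoms: none
Why: Ionic hydrogenation of an ortho/para-hydroxy benzaldehyde, whose strongly stabilised benzylic cations accept hydride twice to give the missing third methyl group, with no free ring position left for Friedel–Crafts dimerisation.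

**Step 12**
Reactants: 22 resorcinol ester
Product: 23 methyl 2,4-bis(benzyloxy)-3,5,6-trimethylbenzoate
Conditions: BnBr, K2CO3, DMF, 60 °C
Reagents that add atoms: benzyl bromide, BrCc1ccccc1
Why: Double Williamson benzylation, warmed in DMF so that the hydrogen-bonded and flanked hydroxyls both react.

**Step 13**
Reactants: 23 methyl ester
Product: 24 2,4-bis(benzyloxy)-3,5,6-trimethylbenzoic acid
Conditions: KOH, DMSO–H2O, 100 °C; then 1 M HCl
Reagents that add atoms: potassium hydroxide, [K+].[OH-]
Why: Saponification of a di-ortho-substituted benzoate, which needs poorly solvated hydroxide at high temperature, conditions to which aryl benzyl ethers are inert.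

**Step 14**
Reactants: 19 primary alcohol; 24 ring B acid
Product: 25 benzyl 6-(benzyloxy)-2-[(2S,3R)-4-{[2,4-bis(benzyloxy)-3,5,6-trimethylbenzoyl]oxy}-3-(tert-butyldimethylsilyloxy)butan-2-yl]-4-methoxy-3-methylbenzoate
Conditions: PPh3, DIAD, THF, 0 °C → rt
Reagents that add atoms: none
Why: Mitsunobu esterification, chosen because the carboxylate of 24 acts as nucleophile at the activated primary C9, so that the shielded acyl carbon of ring B never has to be attacked and no stereocentre is involved.

**Step 15**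
Reactants: 25 silyl ether
Product: 26 benzyl 6-(benzyloxy)-2-[(2S,3R)-4-{[2,4-bis(benzyloxy)-3,5,6-trimethylbenzoyl]oxy}-3-hydroxybutan-2-yl]-4-methoxy-3-methylbenzoate
Conditions: HF·pyridine, pyridine, THF, 0 °C → rt; crude product used at once
Reagents that add atoms: none
Why: Fluoride desilylation in a weakly acidic buffered medium, in which no C3 alkoxide is formed, so that attack on the twisted di-ortho-substituted C1 ester and acyl migration from O9 should stay slow.

**Step 16**
Reactants: 26 secondary alcohol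
Product: 27 benzyl 6-(benzyloxy)-2-[(2S)-4-{[2,4-bis(benzyloxy)-3,5,6-trimethylbenzoyl]oxy}-3-oxobutan-2-yl]-4-methoxy-3-methylbenzoate
Conditions: Dess–Martin periodinane, CH2Cl2, 0 °C → rt; short filtration through neutral silica
Reagents that add atoms: none
Why: Dess–Martin oxidation, a base-free method that raises C3 to the ketone without enolising the now doubly activated C4–H.

**Step 17**
Reactants: 27 keto tetrabenzyl compound
Product: 29 [(3R,4S)-3,8-dihydroxy-6-methoxy-4,5-dimethyl-1-oxo-3,4-dihydro-1H-isochromen-3-yl]methyl 2,4-dihydroxy-3,5,6-trimethylbenzoate, via keto acid 28 (not isolated)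
Conditions: H2 (1 atm), 10% Pd/C, EtOAc, rt; no acid in work-up
Reagents that add atoms: none
Why: Catalytic hydrogenolysis removes the benzyl ester and the three aryl benzyl ethers under neutral conditions, and the freed C1 acid of 28 adds to the electrophilic α-acyloxy C3 ketone (ring–chain tautomerism, 6-exo-trig), C3 being set under thermodynamic control by C4, because the C4 methyl stands pseudoaxial to avoid the peri C5 methyl and the anomerically favoured axial OH anti to it, with the CH2O-acyl arm equatorial, is the (3R) isomer.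

**Compound list**
1 | (R)-4-benzyl-3-propionyloxazolidin-2-one | CCC(=O)N1[C@H](Cc2ccccc2)COC1=O | starting material
2 | 2-[(4-methoxybenzyl)oxy]acetaldehyde | COc1ccc(COCC=O)cc1 | starting material
3 | (Z)-dibutylboron enolate of 1 | C/C=C(\OB(CCCC)CCCC)N1[C@H](Cc2ccccc2)COC1=O | intermediate
4 | (R)-4-benzyl-3-[(2R,3R)-3-hydroxy-4-(4-methoxybenzyloxy)-2-methylbutanoyl]oxazolidin-2-one | O=C1OC[C@@H](Cc2ccccc2)N1C(=O)[C@H](C)[C@@H](O)COCc1ccc(OC)cc1 | intermediate
5 | (2R,3R)-3-hydroxy-N-methoxy-4-(4-methoxybenzyloxy)-N,2-dimethylbutanamide | CON(C)C(=O)[C@H](C)[C@@H](O)COCc1ccc(OC)cc1 | intermediate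
6 | (2R,3R)-3-(tert-butyldimethylsilyloxy)-N-methoxy-4-(4-methoxybenzyloxy)-N,2-dimethylbutanamide | CON(C)C(=O)[C@H](C)[C@@H](O[Si](C)(C)C(C)(C)C)COCc1ccc(OC)cc1 | intermediate
7 | 2,2,6-trimethyl-4H-1,3-dioxin-4-one | CC1=CC(=O)OC(C)(C)O1 | starting material
8 | propionyl chloride | CCC(=O)Cl | starting material
9 | lithium 2,2-dimethyl-6-methylidene-6H-1,3-dioxin-4-olate | [Li+].C=C1C=C([O-])OC(C)(C)O1 | intermediate
10 | 2,2-dimethyl-6-(2-oxobutyl)-4H-1,3-dioxin-4-one | CCC(=O)CC1=CC(=O)OC(C)(C)O1 | intermediate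
11 | dilithio dianion of 10 | [Li+].[Li+].CC=C([O-])C=C1C=C([O-])OC(C)(C)O1 | intermediate
12 | dilithium tetrahedral adduct of 11 and 6 | [Li+].[Li+].CON(C)C([O-])(C(C)C(=O)C=C1C=C([O-])OC(C)(C)O1)[C@H](C)[C@@H](O[Si](C)(C)C(C)(C)C)COCc1ccc(OC)cc1 | intermediate
13 | 6-[(5R,6R)-6-(tert-butyldimethylsilyloxy)-7-(4-methoxybenzyloxy)-3,5-dimethyl-2,4-dioxoheptyl]-2,2-dimethyl-4H-1,3-dioxin-4-one | CC1(C)OC(=CC(=O)O1)CC(=O)C(C)C(=O)[C@H](C)[C@@H](O[Si](C)(C)C(C)(C)C)COCc1ccc(OC)cc1 | intermediate
14 | 5-[(2R,3R-derived) 3-(tert-butyldimethylsilyloxy)-4-(4-methoxybenzyloxy)butan-2-yl]-5-hydroxy-2,2,6-trimethyl-5,6-dihydro-4H-1,3-benzodioxine-4,7(8H)-dione (ring centres undefined) | CC1(C)OC2=C(C(=O)O1)C(O)([C@H](C)[C@@H](O[Si](C)(C)C(C)(C)C)COCc1ccc(OC)cc1)C(C)C(=O)C2 | intermediate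
15 | 5-[(2S,3R)-3-(tert-butyldimethylsilyloxy)-4-(4-methoxybenzyloxy)butan-2-yl]-7-hydroxy-2,2,6-trimethyl-4H-1,3-benzodioxin-4-one | Oc1cc2OC(C)(C)OC(=O)c2c(c1C)[C@H](C)[C@@H](O[Si](C)(C)C(C)(C)C)COCc1ccc(OC)cc1 | intermediate
16 | 5-[(2S,3R)-3-(tert-butyldimethylsilyloxy)-4-(4-methoxybenzyloxy)butan-2-yl]-7-methoxy-2,2,6-trimethyl-4H-1,3-benzodioxin-4-one | COc1cc2OC(C)(C)OC(=O)c2c(c1C)[C@H](C)[C@@H](O[Si](C)(C)C(C)(C)C)COCc1ccc(OC)cc1 | intermediate
17 | benzyl 2-[(2S,3R)-3-(tert-butyldimethylsilyloxy)-4-(4-methoxybenzyloxy)butan-2-yl]-6-hydroxy-4-methoxy-3-methylbenzoate (in the flask as its sodium phenoxide) | COc1cc(O)c(C(=O)OCc2ccccc2)c(c1C)[C@H](C)[C@@H](O[Si](C)(C)C(C)(C)C)COCc1ccc(OC)cc1 | intermediate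
18 | benzyl 6-(benzyloxy)-2-[(2S,3R)-3-(tert-butyldimethylsilyloxy)-4-(4-methoxybenzyloxy)butan-2-yl]-4-methoxy-3-methylbenzoate | COc1cc(OCc2ccccc2)c(C(=O)OCc2ccccc2)c(c1C)[C@H](C)[C@@H](O[Si](C)(C)C(C)(C)C)COCc1ccc(OC)cc1 | intermediate
19 | benzyl 6-(benzyloxy)-2-[(2S,3R)-3-(tert-butyldimethylsilyloxy)-4-hydroxybutan-2-yl]-4-methoxy-3-methylbenzoate | COc1cc(OCc2ccccc2)c(C(=O)OCc2ccccc2)c(c1C)[C@H](C)[C@@H](O[Si](C)(C)C(C)(C)C)CO | intermediate
20 | methyl 2,4-dihydroxy-3,6-dimethylbenzoate | COC(=O)c1c(C)cc(O)c(C)c1O | starting material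
21 | methyl 5-formyl-2,4-dihydroxy-3,6-dimethylbenzoate | COC(=O)c1c(C)c(C=O)c(O)c(C)c1O | intermediate
22 | methyl 2,4-dihydroxy-3,5,6-trimethylbenzoate | COC(=O)c1c(C)c(C)c(O)c(C)c1O | intermediate
23 | methyl 2,4-bis(benzyloxy)-3,5,6-trimethylbenzoate | COC(=O)c1c(C)c(C)c(OCc2ccccc2)c(C)c1OCc1ccccc1 | intermediate
24 | 2,4-bis(benzyloxy)-3,5,6-trimethylbenzoic acid | OC(=O)c1c(C)c(C)c(OCc2ccccc2)c(C)c1OCc1ccccc1 | intermediate
25 | benzyl 6-(benzyloxy)-2-[(2S,3R)-4-{[2,4-bis(benzyloxy)-3,5,6-trimethylbenzoyl]oxy}-3-(tert-butyldimethylsilyloxy)butan-2-yl]-4-methoxy-3-methylbenzoate | COc1cc(OCc2ccccc2)c(C(=O)OCc2ccccc2)c(c1C)[C@H](C)[C@@H](O[Si](C)(C)C(C)(C)C)COC(=O)c1c(C)c(C)c(OCc2ccccc2)c(C)c1OCc1ccccc1 | intermediate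
26 | benzyl 6-(benzyloxy)-2-[(2S,3R)-4-{[2,4-bis(benzyloxy)-3,5,6-trimethylbenzoyl]oxy}-3-hydroxybutan-2-yl]-4-methoxy-3-methylbenzoate | COc1cc(OCc2ccccc2)c(C(=O)OCc2ccccc2)c(c1C)[C@H](C)[C@@H](O)COC(=O)c1c(C)c(C)c(OCc2ccccc2)c(C)c1OCc1ccccc1 | intermediate
27 | benzyl 6-(benzyloxy)-2-[(2S)-4-{[2,4-bis(benzyloxy)-3,5,6-trimethylbenzoyl]oxy}-3-oxobutan-2-yl]-4-methoxy-3-methylbenzoate | COc1cc(OCc2ccccc2)c(C(=O)OCc2ccccc2)c(c1C)[C@H](C)C(=O)COC(=O)c1c(C)c(C)c(OCc2ccccc2)c(C)c1OCc1ccccc1 | intermediate
28 | 2-[(2S)-4-{(2,4-dihydroxy-3,5,6-trimethylbenzoyl)oxy}-3-oxobutan-2-yl]-6-hydroxy-4-methoxy-3-methylbenzoic acid | COc1cc(O)c(C(=O)O)c(c1C)[C@H](C)C(=O)COC(=O)c1c(C)c(C)c(O)c(C)c1O | intermediate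
29 | [(3R,4S)-3,8-dihydroxy-6-methoxy-4,5-dimethyl-1-oxo-3,4-dihydro-1H-isochromen-3-yl]methyl 2,4-dihydroxy-3,5,6-trimethylbenzoate | COc1cc(O)c2c(c1C)[C@H](C)[C@](O)(COC(=O)c1c(C)c(C)c(O)c(C)c1O)OC2=O | target

**Step count**
- Total step count: 17.
- Longest linear sequence: 12 steps (1, 2, 3, 5, 6, 7, 8, 9, 14, 15, 16, 17).

**Steps most likely to fail**

**Step 6.**
- What may go wrong: the extended enolate may add too slowly to the doubly α-branched C4a carbonyl. Closure through an enol oxygen, or gradual loss of configuration at C4, could then take over.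
- The fallback sets out from 13 and replaces the ring-bound vinylogous nucleophile by a free β-keto ester methylene.
- Heating 13 with benzyl alcohol in toluene at 110 °C should expel acetone by retro-hetero-Diels–Alder reaction. The acylketene is trapped to give the benzyl 3,5,7-trioxodecanoate F1.
- The more acidic and conformationally free C8a methylene of F1 should close onto C4a with Cs2CO3 in THF. Acetic acid then completes the dehydration and gives the benzyl resorcylate F2.
- One equivalent of MeI with K2CO3 in acetone should methylate only the C6 hydroxyl, because the C8 hydroxyl is hydrogen-bonded to the ester. This gives 17.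
- The route is rejoined at 17 with the benzylation half of step 8. The ring opening of step 8 is no longer needed.

**Step 5.**
- What may go wrong: the secondary carbanion terminus may add sluggishly to the α-branched amide. Proton transfer from the amide, followed by loss of the silyloxy group, could then consume the material.
- The fallback sets out from 6 and raises the electrophilicity of C4a.
- Reduction with iBu2AlH in THF at −78 °C should give the aldehyde F3.
- The dianion 11 (made from 10 as in step 5) should add to F3 in an aldol addition to give the β-hydroxy ketone F4. Its mixture of diastereomers does not matter, because both new centres become sp2.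
- Dess–Martin periodinane in CH2Cl2 should oxidise the carbinol and return the route at 13.

**Step 15.**
- What may go wrong: once the C3 hydroxyl is free it may attack the neighbouring C1 benzyl ester. This six-ring lactonisation, with loss of benzyl alcohol, would lock C3 at the alcohol level. Migration of the ring B acyl group from O9 to O3 is a second possible leak.
- The fallback sets out from 16 and carries C1 as a fluoride-labile ester, so that C1 is already a non-electrophilic carboxylate when C3–OH appears.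
- Opening of 16 with lithium 2-(trimethylsilyl)ethoxide in THF, followed by BnBr and K2CO3 in DMF, should give the 2-(trimethylsilyl)ethyl ester F5.
- DDQ as in step 9 should give the primary alcohol F6.
- Mitsunobu coupling of F6 with 24 as in step 14 should give the diester F7.
- Excess Bu4NF in THF should cleave the silylethyl ester first and the hindered silyl ether second. This gives the hydroxy acid F8, which is kept as its tetrabutylammonium carboxylate.
- Dess–Martin oxidation of this salt, followed by a mildly acidic buffer wash, should give the tri-O-benzyl lactol F9.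
- Hydrogenolysis of F9 as in step 17 returns the route at 29.

**Further compounds**
F1 | step 6 | benzyl (8R,9R)-9-(tert-butyldimethylsilyloxy)-10-(4-methoxybenzyloxy)-6,8-dimethyl-3,5,7-trioxodecanoate | O=C(OCc1ccccc1)CC(=O)CC(=O)C(C)C(=O)[C@H](C)[C@@H](O[Si](C)(C)C(C)(C)C)COCc1ccc(OC)cc1
F2 | step 6 | benzyl 2-[(2S,3R)-3-(tert-butyldimethylsilyloxy)-4-(4-methoxybenzyloxy)butan-2-yl]-4,6-dihydroxy-3-methylbenzoate | Oc1cc(O)c(C(=O)OCc2ccccc2)c(c1C)[C@H](C)[C@@H](O[Si](C)(C)C(C)(C)C)COCc1ccc(OC)cc1
F3 | step 5 | (2R,3R)-3-(tert-butyldimethylsilyloxy)-4-(4-methoxybenzyloxy)-2-methylbutanal | O=C[C@H](C)[C@@H](O[Si](C)(C)C(C)(C)C)COCc1ccc(OC)cc1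
F4 | step 5 | 6-[6-(tert-butyldimethylsilyloxy)-4-hydroxy-7-(4-methoxybenzyloxy)-3,5-dimethyl-2-oxoheptyl]-2,2-dimethyl-4H-1,3-dioxin-4-one (chain centres from 6 retained, new centres mixed) | CC1(C)OC(=CC(=O)O1)CC(=O)C(C)C(O)[C@H](C)[C@@H](O[Si](C)(C)C(C)(C)C)COCc1ccc(OC)cc1
F5 | step 15 | 2-(trimethylsilyl)ethyl 6-(benzyloxy)-2-[(2S,3R)-3-(tert-butyldimethylsilyloxy)-4-(4-methoxybenzyloxy)butan-2-yl]-4-methoxy-3-methylbenzoate | COc1cc(OCc2ccccc2)c(C(=O)OCC[Si](C)(C)C)c(c1C)[C@H](C)[C@@H](O[Si](C)(C)C(C)(C)C)COCc1ccc(OC)cc1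
F6 | step 15 | 2-(trimethylsilyl)ethyl 6-(benzyloxy)-2-[(2S,3R)-3-(tert-butyldimethylsilyloxy)-4-hydroxybutan-2-yl]-4-methoxy-3-methylbenzoate | COc1cc(OCc2ccccc2)c(C(=O)OCC[Si](C)(C)C)c(c1C)[C@H](C)[C@@H](O[Si](C)(C)C(C)(C)C)CO
F7 | step 15 | 2-(trimethylsilyl)ethyl 6-(benzyloxy)-2-[(2S,3R)-4-{[2,4-bis(benzyloxy)-3,5,6-trimethylbenzoyl]oxy}-3-(tert-butyldimethylsilyloxy)butan-2-yl]-4-methoxy-3-methylbenzoate | COc1cc(OCc2ccccc2)c(C(=O)OCC[Si](C)(C)C)c(c1C)[C@H](C)[C@@H](O[Si](C)(C)C(C)(C)C)COC(=O)c1c(C)c(C)c(OCc2ccccc2)c(C)c1OCc1ccccc1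
F8 | step 15 | 6-(benzyloxy)-2-[(2S,3R)-4-{[2,4-bis(benzyloxy)-3,5,6-trimethylbenzoyl]oxy}-3-hydroxybutan-2-yl]-4-methoxy-3-methylbenzoic acid | COc1cc(OCc2ccccc2)c(C(=O)O)c(c1C)[C@H](C)[C@@H](O)COC(=O)c1c(C)c(C)c(OCc2ccccc2)c(C)c1OCc1ccccc1
F9 | step 15 | [(3R,4S)-8-(benzyloxy)-3-hydroxy-6-methoxy-4,5-dimethyl-1-oxo-3,4-dihydro-1H-isochromen-3-yl]methyl 2,4-bis(benzyloxy)-3,5,6-trimethylbenzoate | COc1cc(OCc2ccccc2)c2c(c1C)[C@H](C)[C@](O)(COC(=O)c1c(C)c(C)c(OCc3ccccc3)c(C)c1OCc1ccccc1)OC2=O
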